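## Retrosynthetic overview

- Target 16 is (3S,5R)-1-(4-hydroxy-3-methoxyphenyl)octane-3,5-diyl diacetate, an open-chain syn-1,3-diol diacetate (chain numbered C1 benzylic to C8); the guaiacyl arene is bought, not built.
- Feature used: the acetoxy carbon C3 is bonded to C2 and stands 1,3 to the carbinol carbon C5, so a C2=C3 double bond grown from the allyl group of eugenol can take its C3 oxygen intramolecularly from a carbonate held on the C5 oxygen.
- Disconnections: free phenol from the triacetate by chemoselective aminolysis; triacetate from the syn-diol; C3–O by iodocarbonate cyclisation; C2=C3 by cross-metathesis; C3–C4 by vinyl Grignard opening of (R)-1,2-epoxypentane, which supplies C5 (R).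
- Ring order: one ring is formed, the temporary six-membered 1,3-dioxan-2-one (O–C5–C4–C3–O–C=O) in step 4; it is opened again in step 6 after the C2 iodide has been reduced.

Key step: step 4

Remark on the chemistry: the cross-metathesis is expected to give mainly the E alkene. Any Z isomer is carried on, because C2 loses its iodine in step 5 and both isomers should lead to the same C3 configuration.

## Route

Step 1
Reactants: 1 (R)-1,2-epoxypentane; 2 vinylmagnesium bromide
Product: 4 (4R)-hept-1-en-4-ol, via bromomagnesium alkoxide 3 (not isolated)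
Conditions: 2 (1.5 equiv), CuI (10 mol%), THF, −30 to 0 °C; then H2O/aq. NH4Cl
Reagents that add atoms: none
Why: Copper-catalysed Grignard opening of a terminal epoxide takes place at the unsubstituted CH2 carbon, so the C–O stereocentre of 1 is untouched and becomes C5 (R) of the chain.

Step 2
Reactants: 4 (4R)-hept-1-en-4-ol; 5 di-tert-butyl dicarbonate
Product: 6 tert-butyl (4R)-hept-1-en-4-yl carbonate
Conditions: 5 (1.5 equiv), DMAP (0.2 equiv), MeCN, rt
Reagents that add atoms: none
Why: DMAP-catalysed O-tert-butoxycarbonylation of the secondary alcohol gives the mixed carbonate without touching the stereocentre or the alkene.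

Step 3
Reactants: 6 tert-butyl (4R)-hept-1-en-4-yl carbonate; 7 eugenol acetate (4-allyl-2-methoxyphenyl acetate)
Product: 8 4-[(2E,5R)-5-(tert-butoxycarbonyloxy)oct-2-en-1-yl]-2-methoxyphenyl acetate
Conditions: 7 (3 equiv), second-generation Grubbs catalyst RuCl2(=CHPh)(H2IMes)(PCy3) (5 mol%), 1,4-benzoquinone (10 mol%), CH2Cl2, 40 °C
Reagents that add atoms: none
Why: Olefin cross-metathesis of two unhindered terminal alkenes is driven by loss of ethylene and steered to the cross product by the excess of cheap 7 (its homodimer re-enters the cycle), with the E isomer favoured; benzoquinone suppresses ruthenium hydride migration of the allylarene double bond.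

Step 4
Reactants: 8 4-[(2E,5R)-5-(tert-butoxycarbonyloxy)oct-2-en-1-yl]-2-methoxyphenyl acetate
Product: 11 4-{(2S)-2-iodo-2-[(4R,6R)-2-oxo-6-propyl-1,3-dioxan-4-yl]ethyl}-2-methoxyphenyl acetate, via iodonium ion 9 (not isolated), via 2-tert-butoxy-1,3-dioxan-2-ylium ion 10 (not isolated)
Conditions: IBr (1.2 equiv, CH2Cl2 solution), toluene, −85 °C, 30 min; then aq. Na2S2O3/NaHCO3
Reagents that add atoms: iodine monobromide, IBr
Why: IBr adds reversibly to the C2=C3 double bond to give iodonium ion 9, the carbonyl oxygen of the C5 tert-butyl carbonate opens it at C3 from the side opposite iodine (new C3–O bond, iodine stays on C2), and the resulting 2-tert-butoxy-1,3-dioxan-2-ylium ion 10 gives up its tert-butyl group to bromide. The closest known reaction type is the electrophile-induced iodocarbonate cyclisation of homoallylic tert-butyl carbonates to cis-4,6-disubstituted 1,3-dioxan-2-ones, used here in its low-temperature IBr form on an E-1,2-disubstituted alkene. The single ring formed, the six-membered carbonate O–C5–C4–C3–O–C(=O), closes in the 6-exo mode, which ring size favours over 7-endo attack at C2 since neither alkene carbon is electronically biased. C3 is controlled by the resident C5 (R) centre through a chair-like transition state that keeps the propyl group and the iodonium-bearing arm equatorial, so the C3–C2 bond comes out cis to the propyl group on the ring (1,3-syn, the C3 configuration of the target). C2 is fixed as 2S by stereospecific anti addition of oxygen and iodine across the E alkene and is only transient, because its iodine is removed in step 5 and any Z alkene should therefore converge on the same C3 configuration. The step needs chemoselectivity for the alkene over the electron-rich arene and kinetic control of the closure; the acetyl group on the phenol lowers the reactivity of the ring toward IBr and toward the iodonium ion, and the low temperature with a short contact time keeps the chair-controlled pathway dominant.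

Step 5
Reactants: 11 4-{(2S)-2-iodo-2-[(4R,6R)-2-oxo-6-propyl-1,3-dioxan-4-yl]ethyl}-2-methoxyphenyl acetate
Product: 13 4-{2-[(4S,6R)-2-oxo-6-propyl-1,3-dioxan-4-yl]ethyl}-2-methoxyphenyl acetate, via C2 alkyl radical 12 (not isolated)
Conditions: Bu3SnH (1.5 equiv), AIBN (0.1 equiv), toluene, 80 °C
Reagents that add atoms: none
Why: Tin hydride radical-chain dehalogenation replaces the C2 iodine by hydrogen without involving the C3 and C5 stereocentres, the carbonate or the aryl acetate; doing this before any base is used avoids epoxide formation or HI elimination in step 6.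

Step 6
Reactants: 13 4-{2-[(4S,6R)-2-oxo-6-propyl-1,3-dioxan-4-yl]ethyl}-2-methoxyphenyl acetate
Product: 14 (3S,5R)-1-(4-hydroxy-3-methoxyphenyl)octane-3,5-diol
Conditions: K2CO3 (2 equiv), MeOH, rt, under argon; then aq. NH4Cl
Reagents that add atoms: none
Why: Base-mediated methanolysis (transesterification) attacks the carbonate and aryl acetate carbonyl carbons only, so the C3–O and C5–O bonds keep their configuration and the syn-diol and the phenol are released together.

Step 7
Reactants: 14 (3S,5R)-1-(4-hydroxy-3-methoxyphenyl)octane-3,5-diol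
Product: 15 (3S,5R)-1-(4-acetoxy-3-methoxyphenyl)octane-3,5-diyl diacetate
Conditions: Ac2O (6 equiv), pyridine, DMAP (5 mol%), CH2Cl2, 0 °C to rt
Reagents that add atoms: acetic anhydride, CC(=O)OC(C)=O
Why: Exhaustive DMAP-catalysed acetylation of the phenol and both secondary alcohols takes place at oxygen and leaves the stereocentres unchanged.

Step 8
Reactants: 15 (3S,5R)-1-(4-acetoxy-3-methoxyphenyl)octane-3,5-diyl diacetate
Product: 16 (3S,5R)-1-(4-hydroxy-3-methoxyphenyl)octane-3,5-diyl diacetate
Conditions: pyrrolidine (1.2 equiv), CH2Cl2, 0 °C to rt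
Reagents that add atoms: none
Why: Chemoselective aminolysis: the aryl acetate, with its phenoxide leaving group, is far more electrophilic than the two secondary alkyl acetates, so a slight excess of pyrrolidine should remove only the phenolic acetyl group.

## Compound list

1 | (R)-1,2-epoxypentane | CCC[C@@H]1CO1 | starting material
2 | vinylmagnesium bromide | C=C[Mg]Br | starting material
3 | bromomagnesium (4R)-hept-1-en-4-olate | CCC[C@H](CC=C)O[Mg]Br | intermediate
4 | (4R)-hept-1-en-4-ol | CCC[C@H](CC=C)O | intermediate
5 | di-tert-butyl dicarbonate | CC(C)(C)OC(=O)OC(=O)OC(C)(C)C | starting material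
6 | tert-butyl (4R)-hept-1-en-4-yl carbonate | CCC[C@H](CC=C)OC(=O)OC(C)(C)C | intermediate
7 | eugenol acetate (4-allyl-2-methoxyphenyl acetate) | COc1cc(CC=C)ccc1OC(C)=O | starting material
8 | 4-[(2E,5R)-5-(tert-butoxycarbonyloxy)oct-2-en-1-yl]-2-methoxyphenyl acetate | CCC[C@H](C/C=C/Cc1ccc(OC(C)=O)c(OC)c1)OC(=O)OC(C)(C)C | intermediate
9 | iodonium (iodiranium) ion of 8, iodine bridging C2 and C3 on the face that leaves C3 open to the carbonate oxygen | CCC[C@H](C[C@@H]1[I+][C@H]1Cc2ccc(OC(C)=O)c(OC)c2)OC(=O)OC(C)(C)C | intermediate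
10 | (4R,6R)-4-[(1S)-2-(4-acetoxy-3-methoxyphenyl)-1-iodoethyl]-2-tert-butoxy-6-propyl-1,3-dioxan-2-ylium ion | CCC[C@@H]1C[C@H]([C@@H](I)Cc2ccc(OC(C)=O)c(OC)c2)O[C+](OC(C)(C)C)O1 | intermediate
11 | 4-{(2S)-2-iodo-2-[(4R,6R)-2-oxo-6-propyl-1,3-dioxan-4-yl]ethyl}-2-methoxyphenyl acetate | CCC[C@@H]1C[C@H]([C@@H](I)Cc2ccc(OC(C)=O)c(OC)c2)OC(=O)O1 | intermediate
12 | secondary alkyl radical at C2 of the cyclic carbonate (iodine removed from 11) | CCC[C@@H]1C[C@H]([CH]Cc2ccc(OC(C)=O)c(OC)c2)OC(=O)O1 | intermediate
13 | 4-{2-[(4S,6R)-2-oxo-6-propyl-1,3-dioxan-4-yl]ethyl}-2-methoxyphenyl acetate | CCC[C@@H]1C[C@H](CCc2ccc(OC(C)=O)c(OC)c2)OC(=O)O1 | intermediate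
14 | (3S,5R)-1-(4-hydroxy-3-methoxyphenyl)octane-3,5-diol | CCC[C@@H](O)C[C@H](CCc1ccc(O)c(OC)c1)O | intermediate
15 | (3S,5R)-1-(4-acetoxy-3-methoxyphenyl)octane-3,5-diyl diacetate | CCC[C@H](C[C@H](CCc1ccc(OC(C)=O)c(OC)c1)OC(C)=O)OC(C)=O | intermediate
16 | (3S,5R)-1-(4-hydroxy-3-methoxyphenyl)octane-3,5-diyl diacetate | CCC[C@H](C[C@H](CCc1ccc(O)c(OC)c1)OC(C)=O)OC(C)=O | target

## Step count and risks

Total step count: 8. Longest linear sequence: 8 steps (1 to 16).

Steps most likely to fail:

1. Step 4 (iodocarbonate cyclisation). The electron-rich arene may be iodinated or may capture the iodonium ion in competition with the carbonate. The 1,3-induction may also erode if the closure leaves kinetic chair control. Fallback, setting out from 6 and coming back at 14: the cyclisation is moved ahead of the arene. Carbonate 6, with its terminal alkene, is treated with IBr in toluene at −85 °C to give (4R,6R)-4-(iodomethyl)-6-propyl-1,3-dioxan-2-one F1. K2CO3 in MeOH converts this into the syn epoxy alcohol (2R)-1-[(2R)-oxiran-2-yl]pentan-2-ol F2. The epoxide is opened at its CH2 carbon, forming the C1–C2 bond, by [4-(benzyloxy)-3-methoxybenzyl]magnesium chloride F3 (3 equiv, from 4-(benzyloxy)-3-methoxybenzyl chloride and Mg turnings) with CuI (10 mol%) in THF at −40 to 0 °C. This gives (3S,5R)-1-[4-(benzyloxy)-3-methoxyphenyl]octane-3,5-diol F4. Hydrogenolysis (H2, 10% Pd/C, EtOAc) then gives triol 14, and steps 7 and 8 follow unchanged.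

2. Step 3 (cross-metathesis). Both terminal alkenes may self-metathesise to a statistical mixture, the allylarene double bond may migrate into conjugation under ruthenium hydride catalysis, and E/Z control may be poor. Fallback, setting out from 1 and coming back at 8: the alkene is built without metathesis. Epoxide 1 is opened with lithium acetylide–ethylenediamine complex (LiC≡CH·H2NCH2CH2NH2, DMSO, rt) to (4R)-hept-1-yn-4-ol F5. This is converted with 5 and DMAP in MeCN into tert-butyl (4R)-hept-1-yn-4-yl carbonate F6. Syn hydroboration with pinacolborane (Cp2Zr(H)Cl 5 mol%, CH2Cl2, rt) gives tert-butyl (1E,4R)-1-(4,4,5,5-tetramethyl-1,3,2-dioxaborolan-2-yl)hept-1-en-4-yl carbonate F7. The coupling partner is made from commercial vanillin acetate by NaBH4 reduction to 4-(hydroxymethyl)-2-methoxyphenyl acetate F8 and bromination with PBr3 to 4-(bromomethyl)-2-methoxyphenyl acetate F9. Suzuki–Miyaura coupling of F7 with F9 (PdCl2(dppf), CsF, THF, 60 °C) should give 8 as the E isomer only.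

3. Step 8 (selective phenol deacetylation). Aminolysis may also reach a secondary acetate, or the aryl acetate may be cleaved incompletely. Fallback, setting out from 14 and coming back at 16: the phenol is masked before acetylation instead of being unmasked after it. Triol 14 is alkylated selectively at the phenol (allyl bromide, K2CO3, acetone, reflux) to give (3S,5R)-1-[3-methoxy-4-(prop-2-en-1-yloxy)phenyl]octane-3,5-diol F10. Acetylation (Ac2O, pyridine, DMAP) gives (3S,5R)-1-[3-methoxy-4-(prop-2-en-1-yloxy)phenyl]octane-3,5-diyl diacetate F11. The allyl ether is then removed with Pd(PPh3)4 (5 mol%) and morpholine in THF at rt to give 16.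

Further compounds
F1 | step 4 | (4R,6R)-4-(iodomethyl)-6-propyl-1,3-dioxan-2-one | CCC[C@@H]1C[C@H](CI)OC(=O)O1
F2 | step 4 | (2R)-1-[(2R)-oxiran-2-yl]pentan-2-ol | CCC[C@@H](O)C[C@@H]1CO1
F3 | step 4 | [4-(benzyloxy)-3-methoxybenzyl]magnesium chloride | COc1cc(C[Mg]Cl)ccc1OCc1ccccc1
F4 | step 4 | (3S,5R)-1-[4-(benzyloxy)-3-methoxyphenyl]octane-3,5-diol | CCC[C@@H](O)C[C@@H](O)CCc1ccc(OCc2ccccc2)c(OC)c1
F5 | step 3 | (4R)-hept-1-yn-4-ol | CCC[C@H](CC#C)O
F6 | step 3 | tert-butyl (4R)-hept-1-yn-4-yl carbonate | CCC[C@H](CC#C)OC(=O)OC(C)(C)C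
F7 | step 3 | tert-butyl (1E,4R)-1-(4,4,5,5-tetramethyl-1,3,2-dioxaborolan-2-yl)hept-1-en-4-yl carbonate | CCC[C@H](C/C=C/B1OC(C)(C)C(C)(C)O1)OC(=O)OC(C)(C)C
F8 | step 3 | 4-(hydroxymethyl)-2-methoxyphenyl acetate | COc1cc(CO)ccc1OC(C)=O
F9 | step 3 | 4-(bromomethyl)-2-methoxyphenyl acetate | COc1cc(CBr)ccc1OC(C)=O
F10 | step 8 | (3S,5R)-1-[3-methoxy-4-(prop-2-en-1-yloxy)phenyl]octane-3,5-diol | CCC[C@@H](O)C[C@H](CCc1ccc(OCC=C)c(OC)c1)O
F11 | step 8 | (3S,5R)-1-[3-methoxy-4-(prop-2-en-1-yloxy)phenyl]octane-3,5-diyl diacetate | CCC[C@H](C[C@H](CCc1ccc(OCC=C)c(OC)c1)OC(C)=O)OC(C)=O
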